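**Retrosynthetic overview**

1. Both benzene rings are bought. Ring A (the benzofuran benzene ring) comes from ester 1 and is taken via 2 to iodide 3. Ring B (the chroman benzene ring) comes from aldehyde 4 and is taken via 5 and 6 to alkyne 7.
2. Disconnection of the bond between ring A and the future furan C3: 3 + 7 give tolane 8 (Sonogashira).
3. Key disconnection: the furan ring, the pyran ring and the 1,1-dimethylallyl group are all unravelled to 8 by isomerisation only. Forward, one flask takes 8 through Claisen phenol 9 and benzofuran 10 to the bicyclised ester 11.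
4. Last disconnection, C5–H back to C5–CO2Me: the ester steers iodination, O-prenylation and the choice of the cyclising phenol, blocks C5, and leaves at the end (11, acid 12, target 13).
5. Ring order: furan ring first, pyran ring second, in the same operation.

Assumption: the target is achiral (no stereocentre, no stereogenic double bond), so it is made as drawn; 1, 4, prenyl bromide, the prenylboronic ester and the Ohira–Bestmann reagent are taken as catalogue compounds.

**Route**

Step 1
Reactants: 1 methyl 2,4,6-trihydroxybenzoate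
Product: 2 methyl 2,4,6-trihydroxy-3-iodobenzoate
Conditions: NIS (1.0 equiv), MeCN, −20 °C to 0 °C, dark
Reagents that add atoms: N-iodosuccinimide, O=C1CCC(=O)N1I
Why: Electrophilic aromatic iodination; the two open ring positions are equivalent, so one equivalent of NIS at low temperature gives a single mono-iodide, and the ester damps over-iodination.

Step 2
Reactants: 2 methyl 2,4,6-trihydroxy-3-iodobenzoate
Product: 3 methyl 2,6-dihydroxy-3-iodo-4-[(3-methylbut-2-en-1-yl)oxy]benzoate
Conditions: prenyl bromide (1.05 equiv), K2CO3 (1.05 equiv), acetone, rt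
Reagents that add atoms: prenyl bromide (1-bromo-3-methylbut-2-ene), CC(C)=CCBr
Why: Williamson etherification under chelation control; only the 4-OH (para to the ester, not hydrogen-bonded, acidified by the ortho iodine) is ionised by one equivalent of carbonate, while the two ester-chelated OH groups stay untouched.

Step 3
Reactants: 4 2-bromo-3,5-dimethoxybenzaldehyde
Product: 5 2-bromo-3,5-dihydroxybenzaldehyde
Conditions: BBr3 (3 equiv), CH2Cl2, −78 °C to rt; then H2O
Reagents that add atoms: none
Why: Lewis-acid cleavage of aryl methyl ethers (BBr3 demethylation), done before any alkene exists so that BBr3 meets only the aryl bromide and the aldehyde.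

Step 4
Reactants: 5 2-bromo-3,5-dihydroxybenzaldehyde
Product: 6 3,5-dihydroxy-2-(3-methylbut-2-en-1-yl)benzaldehyde
Conditions: prenyl-B(pin) (1.5 equiv), PdCl2(IPent)(3-chloropyridine) (2 mol %; IPent = 1,3-bis[2,6-di(pentan-3-yl)phenyl]imidazol-2-ylidene), KOH (aq, 2 M), THF, 60 °C
Reagents that add atoms: 4,4,5,5-tetramethyl-2-(3-methylbut-2-en-1-yl)-1,3,2-dioxaborolane, CC(C)=CCB1OC(C)(C)C(C)(C)O1
Why: Suzuki–Miyaura allyl–aryl coupling; the very bulky carbene ligand makes reductive elimination occur at the unsubstituted allyl terminus, so the linear prenyl arene and not the 1,1-dimethylallyl isomer is formed, and the free phenols and the aldehyde tolerate the aqueous base.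

Step 5
Reactants: 6 3,5-dihydroxy-2-(3-methylbut-2-en-1-yl)benzaldehyde
Product: 7 5-ethynyl-4-(3-methylbut-2-en-1-yl)benzene-1,3-diol
Conditions: dimethyl (1-diazo-2-oxopropyl)phosphonate (1.5 equiv), K2CO3 (4 equiv), MeOH, 0 °C to rt
Reagents that add atoms: dimethyl (1-diazo-2-oxopropyl)phosphonate (Ohira–Bestmann reagent), COP(=O)(OC)C(=[N+]=[N-])C(C)=O
Why: Seyferth–Gilbert homologation in the Ohira–Bestmann variant; carbonate in methanol converts the aldehyde to the terminal alkyne without touching the prenyl group, the extra base covering the two phenols.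

Step 6
Reactants: 3 methyl 2,6-dihydroxy-3-iodo-4-[(3-methylbut-2-en-1-yl)oxy]benzoate; 7 5-ethynyl-4-(3-methylbut-2-en-1-yl)benzene-1,3-diol
Product: 8 methyl 3-{[3,5-dihydroxy-2-(3-methylbut-2-en-1-yl)phenyl]ethynyl}-2,6-dihydroxy-4-[(3-methylbut-2-en-1-yl)oxy]benzoate
Conditions: PdCl2(PPh3)2 (3 mol %), CuI (5 mol %), Et3N, THF (degassed), rt
Reagents that add atoms: none
Why: Sonogashira coupling; the aryl iodide couples at room temperature, where the ester-chelated ortho OH does not add to the new alkyne and the aryl prenyl ether is not ionised by zerovalent palladium.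

Step 7
Reactants: 8 methyl 3-{[3,5-dihydroxy-2-(3-methylbut-2-en-1-yl)phenyl]ethynyl}-2,6-dihydroxy-4-[(3-methylbut-2-en-1-yl)oxy]benzoate
Product: 11 methyl 4,6-dihydroxy-2-(7-hydroxy-2,2-dimethyl-3,4-dihydro-2H-chromen-5-yl)-7-(2-methylbut-3-en-2-yl)-1-benzofuran-5-carboxylate, via Claisen alkynylphenol 9 (not isolated), via open-chain benzofuran ester 10 (not isolated)
Conditions: 1,4-dioxane, 170 °C (sealed tube), 45 min; then Cs2CO3 (20 mol %), 100 °C; then TsOH·H2O (80 mol %), 70 °C
Reagents that add atoms: none
Why: Proposed new method: a one-flask triple isomerisation in which the aromatic Claisen rearrangement ([3,3]; the prenyl ether can deliver only to the one free ortho carbon, so the 1,1-dimethylallyl group lands next to the oxygen it frees) is followed by carbonate-catalysed 5-endo-dig addition of that newly freed phenol (para to the ester, the most acidic OH and the only one on ring A not tied to the ester carbonyl by a hydrogen bond) to the alkyne, and then by TsOH-catalysed Markovnikov 6-endo closure of the ring B ortho-prenylphenol through the tertiary cation, which forms far faster than the secondary cation from the monosubstituted 1,1-dimethylallyl alkene while the ester keeps C5 blocked and the neighbouring OH groups chelated; the closest known reaction types are the tandem Claisen rearrangement/cycloisomerisation of ortho-alkynyl aryl allyl ethers to 7-allylbenzofurans and the acid cyclisation of ortho-prenylphenols to 2,2-dimethylchromans, and no stereocentre is created.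

Step 8
Reactants: 11 methyl 4,6-dihydroxy-2-(7-hydroxy-2,2-dimethyl-3,4-dihydro-2H-chromen-5-yl)-7-(2-methylbut-3-en-2-yl)-1-benzofuran-5-carboxylate
Product: 13 2-(7-hydroxy-2,2-dimethyl-3,4-dihydro-2H-chromen-5-yl)-7-(2-methylbut-3-en-2-yl)-1-benzofuran-4,6-diol, via benzofuran-5-carboxylic acid 12 (not isolated)
Conditions: KOH (aq, 2 M)/MeOH, reflux, argon; then HCl (aq) to pH 3, 50 °C
Reagents that add atoms: none
Why: Saponification followed by protodecarboxylation; the acid flanked by two OH groups on a phloroglucinol-type ring loses CO2 by ipso-protonation on mild acidification (the standard removal of a resorcylate ester blocking group), and the 1,1-dimethylallyl group (quaternary allylic carbon, cannot isomerise) and the chroman are inert to base.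

**Compound list**

1 | methyl 2,4,6-trihydroxybenzoate | COC(=O)c1c(O)cc(O)cc1O | starting material
2 | methyl 2,4,6-trihydroxy-3-iodobenzoate | COC(=O)c1c(O)cc(O)c(I)c1O | intermediate
3 | methyl 2,6-dihydroxy-3-iodo-4-[(3-methylbut-2-en-1-yl)oxy]benzoate | COC(=O)c1c(O)cc(OCC=C(C)C)c(I)c1O | intermediate
4 | 2-bromo-3,5-dimethoxybenzaldehyde | COc1cc(OC)c(Br)c(C=O)c1 | starting material
5 | 2-bromo-3,5-dihydroxybenzaldehyde | Oc1cc(O)c(Br)c(C=O)c1 | intermediate
6 | 3,5-dihydroxy-2-(3-methylbut-2-en-1-yl)benzaldehyde | CC(C)=CCc1c(O)cc(O)cc1C=O | intermediate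
7 | 5-ethynyl-4-(3-methylbut-2-en-1-yl)benzene-1,3-diol | CC(C)=CCc1c(O)cc(O)cc1C#C | intermediate
8 | methyl 3-{[3,5-dihydroxy-2-(3-methylbut-2-en-1-yl)phenyl]ethynyl}-2,6-dihydroxy-4-[(3-methylbut-2-en-1-yl)oxy]benzoate | COC(=O)c1c(O)cc(OCC=C(C)C)c(C#Cc2cc(O)cc(O)c2CC=C(C)C)c1O | intermediate
9 | methyl 3-{[3,5-dihydroxy-2-(3-methylbut-2-en-1-yl)phenyl]ethynyl}-2,4,6-trihydroxy-5-(2-methylbut-3-en-2-yl)benzoate | COC(=O)c1c(O)c(C(C)(C)C=C)c(O)c(C#Cc2cc(O)cc(O)c2CC=C(C)C)c1O | intermediate
10 | methyl 2-[3,5-dihydroxy-2-(3-methylbut-2-en-1-yl)phenyl]-4,6-dihydroxy-7-(2-methylbut-3-en-2-yl)-1-benzofuran-5-carboxylate | COC(=O)c1c(O)c(C(C)(C)C=C)c2oc(-c3cc(O)cc(O)c3CC=C(C)C)cc2c1O | intermediate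
11 | methyl 4,6-dihydroxy-2-(7-hydroxy-2,2-dimethyl-3,4-dihydro-2H-chromen-5-yl)-7-(2-methylbut-3-en-2-yl)-1-benzofuran-5-carboxylate | COC(=O)c1c(O)c(C(C)(C)C=C)c2oc(-c3cc(O)cc4OC(C)(C)CCc34)cc2c1O | intermediate
12 | 4,6-dihydroxy-2-(7-hydroxy-2,2-dimethyl-3,4-dihydro-2H-chromen-5-yl)-7-(2-methylbut-3-en-2-yl)-1-benzofuran-5-carboxylic acid | OC(=O)c1c(O)c(C(C)(C)C=C)c2oc(-c3cc(O)cc4OC(C)(C)CCc34)cc2c1O | intermediate
13 | 2-(7-hydroxy-2,2-dimethyl-3,4-dihydro-2H-chromen-5-yl)-7-(2-methylbut-3-en-2-yl)-1-benzofuran-4,6-diol (achiral) | C=CC(C)(C)c1c(O)cc(O)c2cc(-c3cc(O)cc4c3CCC(C)(C)O4)oc12 | target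

**Step count and risks**

Total step count: 8. Longest linear sequence: 6 (steps 3, 4, 5, 6, 7, 8, starting from 4).

The three steps most likely to fail:

Step 7 (the one-flask Claisen/furan/pyran sequence). The ester-chelated 2-OH of 9 may compete with the 4-OH in the furan closure, or 9 may cyclise thermally onto its own 1,1-dimethylallyl group before the base is added. The fallback sets out from 3 and comes back at 11. It caps the two chelated phenols first, so that regiocontrol rests on a protecting group instead of on chelation. NaH and MOMCl in DMF turn 3 into methyl 3-iodo-2,6-bis(methoxymethoxy)-4-[(3-methylbut-2-en-1-yl)oxy]benzoate F1. Sonogashira coupling of this with 7, as in step 6, gives the tolane methyl 3-{[3,5-dihydroxy-2-(3-methylbut-2-en-1-yl)phenyl]ethynyl}-2,6-bis(methoxymethoxy)-4-[(3-methylbut-2-en-1-yl)oxy]benzoate F2. Cs2CO3 in DMF at 150 °C (base present from the start, since ring A now has no free OH) gives the Claisen phenol methyl 3-{[3,5-dihydroxy-2-(3-methylbut-2-en-1-yl)phenyl]ethynyl}-4-hydroxy-2,6-bis(methoxymethoxy)-5-(2-methylbut-3-en-2-yl)benzoate F3, which is not isolated. Its single ring A phenoxide closes at once to the protected benzofuran methyl 2-[3,5-dihydroxy-2-(3-methylbut-2-en-1-yl)phenyl]-4,6-bis(methoxymethoxy)-7-(2-methylbut-3-en-2-yl)-1-benzofuran-5-carboxylate F4. HCl in MeOH at 60 °C then removes both MOM groups (giving 10) and closes the pyran ring, delivering 11.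

Step 6 (Sonogashira coupling of two unprotected polyphenols). The chelated OH next to the new alkyne may cyclise early and give the wrong benzofuran, or zerovalent palladium may ionise the activated aryl prenyl ether. The fallback sets out from 3 and comes back at 10. It runs the Claisen shift before the coupling. Heating 3 alone (1,4-dioxane, 170 °C) gives methyl 2,4,6-trihydroxy-3-iodo-5-(2-methylbut-3-en-2-yl)benzoate F5. Coupling of this with 7 (PdCl2(PPh3)2, CuI, Et3N, DMF, 60 °C) forms 9 in the flask, and under these basic, copper-containing conditions the non-chelated 4-OH closes the furan directly. Any cyclisation during the coupling is now productive, and no prenyl ether meets the palladium catalyst. Compound 10 is isolated and treated with TsOH·H2O in dioxane at 70 °C, as in the last stage of step 7, to give 11.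

Step 4 (prenyl Suzuki–Miyaura coupling). Coupling through the substituted allyl terminus would give the 1,1-dimethylallyl isomer, and the doubly ortho-substituted bromophenol is a sluggish partner. The fallback sets out from 5 and comes back at 6. It builds the prenyl group in two stages. Suzuki–Miyaura coupling of 5 with allylboronic acid pinacol ester (a symmetrical allyl group, so no regiochemical question) gives 3,5-dihydroxy-2-(prop-2-en-1-yl)benzaldehyde F6. Cross-metathesis with excess 2-methylbut-2-ene and RuCl2(=CHPh)(PCy3)(H2IMes), the second-generation Grubbs catalyst (H2IMes = 1,3-dimesitylimidazolidin-2-ylidene), in CH2Cl2 at 40 °C then gives 6.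

**Further compounds**

F1 | step 7 | methyl 3-iodo-2,6-bis(methoxymethoxy)-4-[(3-methylbut-2-en-1-yl)oxy]benzoate | COC(=O)c1c(OCOC)cc(OCC=C(C)C)c(I)c1OCOC
F2 | step 7 | methyl 3-{[3,5-dihydroxy-2-(3-methylbut-2-en-1-yl)phenyl]ethynyl}-2,6-bis(methoxymethoxy)-4-[(3-methylbut-2-en-1-yl)oxy]benzoate | COC(=O)c1c(OCOC)cc(OCC=C(C)C)c(C#Cc2cc(O)cc(O)c2CC=C(C)C)c1OCOC
F3 | step 7 | methyl 3-{[3,5-dihydroxy-2-(3-methylbut-2-en-1-yl)phenyl]ethynyl}-4-hydroxy-2,6-bis(methoxymethoxy)-5-(2-methylbut-3-en-2-yl)benzoate | COC(=O)c1c(OCOC)c(C(C)(C)C=C)c(O)c(C#Cc2cc(O)cc(O)c2CC=C(C)C)c1OCOC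
F4 | step 7 | methyl 2-[3,5-dihydroxy-2-(3-methylbut-2-en-1-yl)phenyl]-4,6-bis(methoxymethoxy)-7-(2-methylbut-3-en-2-yl)-1-benzofuran-5-carboxylate | COC(=O)c1c(OCOC)c(C(C)(C)C=C)c2oc(-c3cc(O)cc(O)c3CC=C(C)C)cc2c1OCOC
F5 | step 6 | methyl 2,4,6-trihydroxy-3-iodo-5-(2-methylbut-3-en-2-yl)benzoate | COC(=O)c1c(O)c(C(C)(C)C=C)c(O)c(I)c1O
F6 | step 4 | 3,5-dihydroxy-2-(prop-2-en-1-yl)benzaldehyde | C=CCc1c(O)cc(O)cc1C=O
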